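**Retrosynthetic overview**
1. Feature: ring C, the benzo ring of the dihydrobenzofuran, has oxygen on two neighbouring carbons, O1 on C7a and the methoxy oxygen on C7. C7a–C7 is read as the two carbons of an ethynyl group on the C2 oxygen. C3a–C4–C5–C6 and the C7 oxygen are read as a 2,4-disubstituted furan bonded to C3.
2. Key disconnection: C3a–C7a and C6–C7 are cut together, so one gold-catalysed furan–ynol ether cascade closes the dihydrofuran ring and ring C. C2 and C3 are set beforehand by an Evans boron syn-aldol of a furylacetyl imide with O-benzylvanillin (syn pair = 2,3-trans ring).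
3. Lactone: the Cα–CH2(ring B) bond is cut first (trans-selective enolate alkylation). The ring C CH2–Cβ bond is cut next (Evans alkylation of a succinate imide with the ring C benzyl bromide, reduction, lactonisation).
4. The ring A/B glycerol ether is made apart as a benzyl bromide by an aryloxyacetate Evans syn-aldol (threo) and Mitsunobu inversion of the carbinol (erythro). Order of ring formation: dihydrofuran ring and ring C together (step 10), then the lactone (step 16). Rings A, B and D are bought.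

Key step: step 10

Locants and abbreviations:
- The dihydrobenzofuran is numbered O1, C2, C3, C3a, C4–C7, C7a.
- Ring D is the C2 aryl group, ring B the aryl ring of the lactone α-benzyl group, and ring A the aryl ring of the glycerol unit.
- Ar = 4-(benzyloxy)-3-methoxyphenyl; TBS = tert-butyldimethylsilyl; TIPS = triisopropylsilyl.
- DHB = (2S,3R)-2-Ar-7-methoxy-3-(TIPSOCH2)-2,3-dihydro-1-benzofuran-5-yl.

Assumption: the SMILES is read as (2S,3R) trans-dihydrobenzofuran, (3R,4R) trans-lactone and (1R,2S) erythro glycerol ether; methyl 5-bromofuran-3-carboxylate and BrZnCH2CO2Et in THF are taken as bought.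

Protecting groups:
- The C5 CH2OH is carried as a TBS ether and not as a p-methoxybenzyl ether. After O-methylation ring C is itself a 4-alkoxy-3-methoxybenzyl system, so an oxidative cleavage could not tell the two benzylic carbons apart.
- The C3 CH2OH is carried as a TIPS ether because it must not migrate to the neighbouring potassium alkoxide in step 9.

Step 1
Reactants: 1 methyl 5-bromofuran-3-carboxylate
Product: 2 (5-bromofuran-3-yl)methanol
Conditions: i-Bu2AlH (2.2 equiv), CH2Cl2, −78 to 0 °C; aq. potassium sodium tartrate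
Reagents that add atoms: none
Why: Ester-to-alcohol reduction with an aluminium hydride: at low temperature i-Bu2AlH should reduce the furoate fully and leave the furan ring and its C–Br bond untouched.

Step 2
Reactants: 2 (5-bromofuran-3-yl)methanol
Product: 3 [(5-bromofuran-3-yl)methoxy](tert-butyl)dimethylsilane
Conditions: TBSCl, imidazole, CH2Cl2, 0 °C to rt
Reagents that add atoms: tert-butyldimethylsilyl chloride, CC(C)(C)[Si](C)(C)Cl
Why: Imidazole-promoted silylation of a primary alcohol: the TBS ether should stand the zinc, boron, hydride and organolithium reagents ahead and can later be removed beside a TIPS ether.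

Step 3
Reactants: 3 silyl-protected bromofuran
Product: 4 ethyl 2-[4-(TBSOCH2)furan-2-yl]acetate
Conditions: BrZnCH2CO2Et (1.5 equiv), Pd2(dba)3 (2 mol %), XPhos (8 mol %), THF, 50 °C
Reagents that add atoms: (2-ethoxy-2-oxoethyl)zinc bromide, CCOC(=O)C[Zn]Br
Why: Negishi-type coupling of a Reformatsky reagent (palladium-catalysed α-arylation of an ester zinc enolate): zerovalent palladium inserts easily into the C–Br bond at the furan α-carbon, and the weakly basic zinc enolate spares the silyl ether.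

Step 4
Reactants: 4 ethyl furylacetate
Product: 5 2-[4-(TBSOCH2)furan-2-yl]acetic acid
Conditions: LiOH, THF–MeOH–H2O, 0 °C to rt; then 1 M HCl to pH 4, 0 °C
Reagents that add atoms: lithium hydroxide, [Li+].[OH-]
Why: Saponification: the unhindered aliphatic ester is cleaved by hydroxide under conditions that a primary TBS ether and the furan tolerate, and the acidification is kept cold and mild for the same reason.

Step 5
Reactants: 5 furylacetic acid; 6 (S)-4-benzyl-1,3-oxazolidin-2-one
Product: 8 (4S)-4-benzyl-3-{2-[4-(TBSOCH2)furan-2-yl]acetyl}-1,3-oxazolidin-2-one, via pivalic mixed anhydride 7 (not isolated)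
Conditions: t-BuCOCl, Et3N, THF, −20 °C; then LiCl, 6, −20 °C to rt
Reagents that add atoms: pivaloyl chloride, CC(C)(C)C(=O)Cl (its atoms stay in 7 only)
Why: N-acylation of an oxazolidinone through a mixed pivalic anhydride (LiCl/Et3N variant): the bulk of the tert-butyl group steers the nitrogen to the furylacetyl carbonyl of 7, and no strong base meets the acidic CH2 group.

Step 6
Reactants: 8 furylacetyl imide; 9 4-(benzyloxy)-3-methoxybenzaldehyde (O-benzylvanillin)
Product: 11 (4S)-4-benzyl-3-{(2R,3S)-3-Ar-3-hydroxy-2-[4-(TBSOCH2)furan-2-yl]propanoyl}-1,3-oxazolidin-2-one, via dibutylboron enolate 10 (not isolated)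
Conditions: Bu2BOTf, Et3N, CH2Cl2, −78 to 0 °C; 9, −78 to 0 °C; pH 7 buffer, MeOH, 30% H2O2, 0 °C
Reagents that add atoms: dibutylboron triflate, CCCCB(CCCC)OS(=O)(=O)C(F)(F)F (its atoms stay in 10 only)
Why: Evans boron syn-aldol reaction: the Z-boron enolate 10 reacts through a closed Zimmerman–Traxler chair on the face turned away from the auxiliary benzyl group, which sets both new centres as the (2R,3S) syn pair, the later C3 (R) and C2 (S) of the dihydrobenzofuran.

Step 7
Reactants: 11 syn-aldol adduct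
Product: 12 (1S,2R)-1-Ar-2-[4-(TBSOCH2)furan-2-yl]propane-1,3-diol
Conditions: LiBH4, MeOH (1 equiv), THF, 0 °C
Reagents that add atoms: none
Why: Reductive cleavage of an N-acyloxazolidinone: LiBH4/MeOH attacks the exocyclic imide carbonyl, frees the auxiliary and gives the primary alcohol at a temperature low enough to hold back retro-aldol cleavage, so both centres are kept.

Step 8
Reactants: 12 diol
Product: 13 (1S,2R)-1-Ar-2-[4-(TBSOCH2)furan-2-yl]-3-(TIPSO)propan-1-ol
Conditions: TIPSCl, imidazole, DMAP (cat.), CH2Cl2, 0 °C to rt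
Reagents that add atoms: triisopropylsilyl chloride, CC(C)[Si](Cl)(C(C)C)C(C)C
Why: Chemoselective silylation: the bulky chlorosilane reacts only at the primary hydroxyl, and TIPS is chosen because it should stay on the primary oxygen when the secondary alkoxide is made in the next step.

Step 9
Reactants: 13 secondary alcohol
Product: 17 (1S,2R)-1-Ar-2-[4-(TBSOCH2)furan-2-yl]-3-(TIPSO)propyl ethynyl ether, via (E)-1,2-dichlorovinyl ether 14 (not isolated), via chloroethynyl ether 15 (not isolated), via lithium alkynyl ether 16 (not isolated)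
Conditions: KH, THF, 0 °C; Cl2C=CHCl, −50 °C to rt; n-BuLi (3 equiv), −78 to −40 °C; MeOH, −78 °C; Et3N-washed silica, kept cold and used at once
Reagents that add atoms: trichloroethylene, ClC=C(Cl)Cl; n-butyllithium, [Li]CCCC (lithium stays in 16 only)
Why: Greene ynol ether synthesis: the potassium alkoxide adds to dichloroacetylene formed from trichloroethylene to give 14, n-BuLi eliminates HCl to 15 and exchanges the last chlorine for lithium to give 16, methanol protonates it, and the C–O bond at the carbinol carbon is never broken, so its configuration is kept.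

Step 10
Reactants: 17 furyl ethynyl ether
Product: 19 (2S,3R)-2-Ar-5-(TBSOCH2)-3-(TIPSOCH2)-2,3-dihydro-1-benzofuran-7-ol, via arene oxide 18 (not isolated)
Conditions: Ph3PAuNTf2 (3 mol %), 4 Å MS, CH2Cl2, −20 °C to rt
Reagents that add atoms: none
Why: Cationic monovalent gold binds the ynol ether, whose oxygen polarises it so that the furan C2=C3 bond attacks the oxygen-bearing alkyne carbon; this 5-exo-dig closure makes C3a–C7a and the dihydrofuran ring and leaves a cyclopropyl gold carbene on the former terminal carbon. The carbene opens with cleavage of the furan C2–O bond to a dienal gold carbene, the aldehyde oxygen adds to the carbene carbon to give an oxepine, and its 6π electrocyclic valence tautomer, arene oxide 18, holds the new C6–C7 bond and thus the six-membered ring C. The oxirane opens at C6–O, because the cation so formed is delocalised onto C7a and stabilised by O1, and loss of the C7 proton gives the C7 phenol. The closest known reaction type is the gold-catalysed furan–yne phenol synthesis (Hashmi phenol synthesis), which is known with alkynyl ether tethers to give 7-hydroxy-2,3-dihydrobenzofurans and is applied here to a branched tether and a 4-substituted furan. No stereocentre is formed and no bond to C2 or C3 is broken, so the syn pair from step 6 appears as the (2S,3R) trans ring. The step needs regioselectivity, secured by the ynol ether polarisation, the short tether and the O1 donor, with the furan C4 substituent carried to C5, and it needs the cyclisation to outrun ionisation of the benzylic C2–O1 bond, a [3,3] shift onto ring D and hydration, for which the low temperature, the dry medium and the intramolecular furan are relied on.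

Step 11
Reactants: 19 C7 phenol
Product: 20 DHB-CH2OTBS, that is (2S,3R)-2-Ar-7-methoxy-5-(TBSOCH2)-3-(TIPSOCH2)-2,3-dihydro-1-benzofuran
Conditions: MeI, K2CO3, acetone, rt
Reagents that add atoms: iodomethane, CI
Why: Williamson O-methylation of a phenol: the only acidic group is the C7 hydroxyl, and carbonate in acetone leaves silyl and benzyl ethers alone.

Step 12
Reactants: 20 bis-silyl ether
Product: 21 DHB-CH2OH (C5 benzylic alcohol)
Conditions: HF·pyridine, pyridine, THF, 0 °C
Reagents that add atoms: none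
Why: Selective desilylation: buffered HF·pyridine cleaves the unhindered primary benzylic TBS ether faster than the bulkier, β-branched TIPS ether, and the non-nucleophilic medium avoids solvolysis at the electron-rich benzylic carbon.

Step 13
Reactants: 21 benzylic alcohol
Product: 22 DHB-CH2Br (C5 benzylic bromide)
Conditions: CBr4, PPh3, CH2Cl2, 0 °C; used at once
Reagents that add atoms: tetrabromomethane, BrC(Br)(Br)Br
Why: Appel reaction: the primary benzylic alcohol is turned into the bromide under neutral conditions that spare the TIPS ether, the benzyl ether and the benzylic C2–O1 bond.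

Step 14
Reactants: 23 4-tert-butoxy-4-oxobutanoic acid (mono-tert-butyl succinate); 24 (R)-4-benzyl-1,3-oxazolidin-2-one
Product: 26 tert-butyl 4-[(4R)-4-benzyl-2-oxo-1,3-oxazolidin-3-yl]-4-oxobutanoate, via pivalic mixed anhydride 25 (not isolated)
Conditions: t-BuCOCl, Et3N, THF, −20 °C; then LiCl, 24, −20 °C to rt
Reagents that add atoms: pivaloyl chloride, CC(C)(C)C(=O)Cl (its atoms stay in 25 only)
Why: N-acylation of an oxazolidinone through a mixed pivalic anhydride: attack falls on the less hindered succinyl carbonyl, and the tert-butyl ester is inert.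

Step 15
Reactants: 26 succinate imide; 22 benzylic bromide
Product: 28 tert-butyl (3R)-4-[(4R)-4-benzyl-2-oxo-1,3-oxazolidin-3-yl]-3-(DHB-methyl)-4-oxobutanoate, via sodium enolate 27 (not isolated)
Conditions: NaN(SiMe3)2, THF, −78 °C; 22, −78 to −40 °C
Reagents that add atoms: sodium bis(trimethylsilyl)amide, C[Si](C)(C)[N-][Si](C)(C)C.[Na+] (sodium stays in 27 only)
Why: Evans asymmetric alkylation: the base deprotonates next to the more acidic imide carbonyl, and the chelated Z-enolate 27 is alkylated by the reactive benzylic bromide on the face opposite the auxiliary benzyl group, which sets the later lactone C4 as R.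

Step 16
Reactants: 28 alkylated imide
Product: 30 (4R)-4-(DHB-methyl)oxolan-2-one, via hydroxy ester 29 (not isolated)
Conditions: LiBH4, MeOH (1 equiv), THF, 0 °C; work-up; p-TsOH·H2O (10 mol %), toluene, 50 °C
Reagents that add atoms: none
Why: Reductive removal of the auxiliary followed by acid-catalysed lactonisation: LiBH4 reduces the imide but not the tert-butyl ester, and γ-hydroxy ester 29 closes to the five-membered lactone with loss of tert-butanol without touching the stereocentre.

Step 17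
Reactants: 31 methyl 4-hydroxy-3-methoxybenzoate (methyl vanillate)
Product: 32 methyl 4-(2-tert-butoxy-2-oxoethoxy)-3-methoxybenzoate
Conditions: BrCH2CO2t-Bu, K2CO3, DMF, rt
Reagents that add atoms: tert-butyl bromoacetate, CC(C)(C)OC(=O)CBr
Why: Williamson ether synthesis: the phenoxide displaces bromide from the activated α-bromo ester by an SN2 reaction.

Step 18
Reactants: 32 tert-butyl ester
Product: 33 2-[2-methoxy-4-(methoxycarbonyl)phenoxy]acetic acid
Conditions: CF3CO2H, CH2Cl2, 0 °C to rt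
Reagents that add atoms: none
Why: Acidolysis of a tert-butyl ester: loss of isobutene frees the aliphatic acid while the methyl benzoate, which cannot ionise in this way, is kept.

Step 19
Reactants: 33 aryloxyacetic acid; 24 (R)-4-benzyl-1,3-oxazolidin-2-one
Product: 35 methyl 4-{2-[(4R)-4-benzyl-2-oxo-1,3-oxazolidin-3-yl]-2-oxoethoxy}-3-methoxybenzoate, via pivalic mixed anhydride 34 (not isolated)
Conditions: t-BuCOCl, Et3N, THF, −20 °C; then LiCl, 24, −20 °C to rt
Reagents that add atoms: pivaloyl chloride, CC(C)(C)C(=O)Cl (its atoms stay in 34 only)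
Why: N-acylation of an oxazolidinone through a mixed pivalic anhydride, as in steps 5 and 14, with the aromatic methyl ester as a spectator.

Step 20
Reactants: 35 aryloxyacetyl imide; 9 O-benzylvanillin
Product: 37 (4R)-4-benzyl-3-{(2R,3S)-3-Ar-3-hydroxy-2-[2-methoxy-4-(methoxycarbonyl)phenoxy]propanoyl}-1,3-oxazolidin-2-one, via dibutylboron enolate 36 (not isolated)
Conditions: Bu2BOTf (1.3 equiv), Et3N, CH2Cl2, −78 to 0 °C; 9, −78 to 0 °C; pH 7 buffer, MeOH, 30% H2O2, 0 °C
Reagents that add atoms: dibutylboron triflate, CCCCB(CCCC)OS(=O)(=O)C(F)(F)F (its atoms stay in 36 only)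
Why: Evans boron syn-aldol reaction of an aryloxyacetyl imide: the Z-enolate 36 and the chair transition state give the syn pair, and the (R)-auxiliary sets the aryloxy carbon in the configuration kept to the end (S after reduction) and the carbinol carbon as S (threo).

Step 21
Reactants: 37 syn-aldol adduct
Product: 38 methyl 4-{[(1S,2S)-1-Ar-1,3-dihydroxypropan-2-yl]oxy}-3-methoxybenzoate (threo)
Conditions: NaBH4, THF–H2O, 0 °C to rt
Reagents that add atoms: none
Why: Reductive cleavage of an N-acyloxazolidinone with NaBH4 in aqueous THF: only the activated imide carbonyl is reduced, so the auxiliary leaves and the methyl benzoate is kept.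

Step 22
Reactants: 38 threo diol
Product: 39 methyl 4-{[(1S,2S)-1-Ar-1-hydroxy-3-(TBSO)propan-2-yl]oxy}-3-methoxybenzoate
Conditions: TBSCl, imidazole, CH2Cl2, 0 °C
Reagents that add atoms: tert-butyldimethylsilyl chloride, CC(C)(C)[Si](C)(C)Cl
Why: Chemoselective silylation: the primary hydroxyl reacts well before the hindered secondary benzylic one.

Step 23
Reactants: 39 threo alcohol
Product: 40 (1R,2S)-1-Ar-3-(TBSO)-2-[2-methoxy-4-(methoxycarbonyl)phenoxy]propyl 4-nitrobenzoate
Conditions: 4-O2NC6H4CO2H, PPh3, DIAD, THF, 0 °C to rt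
Reagents that add atoms: 4-nitrobenzoic acid, OC(=O)c1ccc(cc1)[N+](=O)[O-]
Why: Mitsunobu reaction in its 4-nitrobenzoic acid variant for hindered alcohols: SN2 displacement of the oxyphosphonium group by the carboxylate inverts the carbinol carbon from S to R and so turns the threo into the erythro series, a change known for aryl glycerol aryl ethers of this type.

Step 24
Reactants: 40 4-nitrobenzoate
Product: 41 methyl 4-{[(1R,2S)-1-Ar-1-hydroxy-3-(TBSO)propan-2-yl]oxy}-3-methoxybenzoate (erythro)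
Conditions: K2CO3 (cat.), MeOH, 0 °C to rt
Reagents that add atoms: none
Why: Base-catalysed transesterification (methanolysis): the activated 4-nitrobenzoate is exchanged at the acyl carbon with retention at the carbinol carbon, and exchange at the methyl benzoate is degenerate.

Step 25
Reactants: 41 erythro alcohol
Product: 42 methyl 4-{[(1R,2S)-1-Ar-1,3-bis(TBSO)propan-2-yl]oxy}-3-methoxybenzoate
Conditions: TBSOTf, 2,6-lutidine, CH2Cl2, −78 to 0 °C
Reagents that add atoms: tert-butyldimethylsilyl triflate, CC(C)(C)[Si](C)(C)OS(=O)(=O)C(F)(F)F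
Why: Silylation of a hindered secondary alcohol with a silyl triflate: the reaction takes place at oxygen under lutidine buffering, so the benzylic centre is not ionised.

Step 26
Reactants: 42 methyl ester
Product: 43 (4-{[(1R,2S)-1-Ar-1,3-bis(TBSO)propan-2-yl]oxy}-3-methoxyphenyl)methanol
Conditions: i-Bu2AlH (2.2 equiv), CH2Cl2, −78 °C; aq. potassium sodium tartrate
Reagents that add atoms: none
Why: Ester-to-alcohol reduction with an aluminium hydride: the benzoate is the only reducible group, and silyl and benzyl ethers are inert.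

Step 27
Reactants: 43 benzylic alcohol
Product: 44 1-(bromomethyl)-4-{[(1R,2S)-1-Ar-1,3-bis(TBSO)propan-2-yl]oxy}-3-methoxybenzene
Conditions: CBr4, PPh3, CH2Cl2, 0 °C; used at once
Reagents that add atoms: tetrabromomethane, BrC(Br)(Br)Br
Why: Appel reaction: neutral conversion of the primary benzylic alcohol into the bromide, which leaves the acid-sensitive benzylic silyl ether in place.

Step 28
Reactants: 30 (4R)-lactone; 44 ring A/B benzylic bromide
Product: 46 (3R,4R)-3-(4-{[(1R,2S)-1-Ar-1,3-bis(TBSO)propan-2-yl]oxy}-3-methoxybenzyl)-4-(DHB-methyl)oxolan-2-one, via lithium enolate 45 (not isolated)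
Conditions: LiN(SiMe3)2, THF, −78 °C; 44, DMPU, −78 to −30 °C
Reagents that add atoms: lithium bis(trimethylsilyl)amide, C[Si](C)(C)[N-][Si](C)(C)C.[Li+] (lithium stays in 45 only)
Why: Alkylation of a γ-butyrolactone enolate, the standard entry to dibenzylbutyrolactone lignans: the bromide approaches the planar enolate 45 anti to the C4 substituent, which sets C3 as R (trans), the isomer also favoured at equilibrium.

Step 29
Reactants: 46 fully protected compound
Product: 47 bis-O-benzyl ether of the target (three hydroxyl groups free)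
Conditions: Bu4NF, AcOH, THF, 0 °C to rt
Reagents that add atoms: none
Why: Fluoride-induced desilylation: buffered fluoride removes both TBS groups and the TIPS group at silicon, so no C–O bond is broken, and the acetic acid keeps the medium from opening or epimerising the lactone.

Step 30
Reactants: 47 bis-benzyl ether
Product: 48 target CNP0298853.1
Conditions: H2 (1 atm), Pd/C (10%), EtOAc–EtOH, rt, stopped when 47 is consumed
Reagents that add atoms: none
Why: Catalytic hydrogenolysis: aryl benzyl ethers are cleaved under neutral conditions faster than the secondary benzylic alcohol or the C2–O1 bond, as is usual for aryl glycerol ethers and phenylcoumarans, and the neutral last step spares the p-hydroxybenzylic centres.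

**Compound list**
1 | methyl 5-bromofuran-3-carboxylate | COC(=O)c1coc(Br)c1 | starting material
2 | (5-bromofuran-3-yl)methanol | OCc1coc(Br)c1 | intermediate
3 | [(5-bromofuran-3-yl)methoxy](tert-butyl)dimethylsilane | CC(C)(C)[Si](C)(C)OCc1coc(Br)c1 | intermediate
4 | ethyl 2-[4-(TBSOCH2)furan-2-yl]acetate | CCOC(=O)Cc1cc(CO[Si](C)(C)C(C)(C)C)co1 | intermediate
5 | 2-[4-(TBSOCH2)furan-2-yl]acetic acid | OC(=O)Cc1cc(CO[Si](C)(C)C(C)(C)C)co1 | intermediate
6 | (S)-4-benzyl-1,3-oxazolidin-2-one | O=C1OC[C@H](Cc2ccccc2)N1 | starting material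
7 | mixed anhydride of 5 and pivalic acid (formed in the flask) | CC(C)(C)C(=O)OC(=O)Cc1cc(CO[Si](C)(C)C(C)(C)C)co1 | intermediate
8 | (4S)-4-benzyl-3-{2-[4-(TBSOCH2)furan-2-yl]acetyl}-1,3-oxazolidin-2-one | O=C1OC[C@H](Cc2ccccc2)N1C(=O)Cc1cc(CO[Si](C)(C)C(C)(C)C)co1 | intermediate
9 | 4-(benzyloxy)-3-methoxybenzaldehyde | COc1cc(C=O)ccc1OCc1ccccc1 | starting material
10 | (Z)-dibutylboron enolate of 8 (formed in the flask) | CCCCB(CCCC)O/C(=C\c1cc(CO[Si](C)(C)C(C)(C)C)co1)N1C(=O)OC[C@@H]1Cc1ccccc1 | intermediate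
11 | (4S)-4-benzyl-3-{(2R,3S)-3-Ar-3-hydroxy-2-[4-(TBSOCH2)furan-2-yl]propanoyl}-1,3-oxazolidin-2-one | CC(C)(C)[Si](C)(C)OCc1coc(c1)[C@H](C(=O)N1C(=O)OC[C@@H]1Cc1ccccc1)[C@@H](c1ccc(OCc2ccccc2)c(OC)c1)O | intermediate
12 | (1S,2R)-1-Ar-2-[4-(TBSOCH2)furan-2-yl]propane-1,3-diol | CC(C)(C)[Si](C)(C)OCc1coc(c1)[C@H](CO)[C@@H](c1ccc(OCc2ccccc2)c(OC)c1)O | intermediate
13 | (1S,2R)-1-Ar-2-[4-(TBSOCH2)furan-2-yl]-3-(TIPSO)propan-1-ol | CC(C)(C)[Si](C)(C)OCc1coc(c1)[C@H](CO[Si](C(C)C)(C(C)C)C(C)C)[C@@H](c1ccc(OCc2ccccc2)c(OC)c1)O | intermediate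
14 | (E)-1,2-dichlorovinyl ether of 13 (formed in the flask) | CC(C)(C)[Si](C)(C)OCc1coc(c1)[C@H](CO[Si](C(C)C)(C(C)C)C(C)C)[C@@H](c1ccc(OCc2ccccc2)c(OC)c1)O/C(Cl)=C\Cl | intermediate
15 | chloroethynyl ether of 13 (formed in the flask) | CC(C)(C)[Si](C)(C)OCc1coc(c1)[C@H](CO[Si](C(C)C)(C(C)C)C(C)C)[C@@H](c1ccc(OCc2ccccc2)c(OC)c1)OC#CCl | intermediate
16 | lithioethynyl ether of 13 (formed in the flask) | CC(C)(C)[Si](C)(C)OCc1coc(c1)[C@H](CO[Si](C(C)C)(C(C)C)C(C)C)[C@@H](c1ccc(OCc2ccccc2)c(OC)c1)OC#C[Li] | intermediate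
17 | (1S,2R)-1-Ar-2-[4-(TBSOCH2)furan-2-yl]-3-(TIPSO)propyl ethynyl ether (key-step precursor) | CC(C)(C)[Si](C)(C)OCc1coc(c1)[C@H](CO[Si](C(C)C)(C(C)C)C(C)C)[C@@H](c1ccc(OCc2ccccc2)c(OC)c1)OC#C | intermediate
18 | C6,C7-arene oxide of the dihydrobenzofuran, oxirane carbons undefined (formed in the flask) | CC(C)(C)[Si](C)(C)OCC1=CC2=C(C3OC31)O[C@H](c1ccc(OCc3ccccc3)c(OC)c1)[C@H]2CO[Si](C(C)C)(C(C)C)C(C)C | intermediate
19 | (2S,3R)-2-Ar-5-(TBSOCH2)-3-(TIPSOCH2)-2,3-dihydro-1-benzofuran-7-ol (key-step product) | CC(C)(C)[Si](C)(C)OCc1cc(O)c2c(c1)[C@H](CO[Si](C(C)C)(C(C)C)C(C)C)[C@@H](c1ccc(OCc3ccccc3)c(OC)c1)O2 | intermediate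
20 | (2S,3R)-2-Ar-7-methoxy-5-(TBSOCH2)-3-(TIPSOCH2)-2,3-dihydro-1-benzofuran | CC(C)(C)[Si](C)(C)OCc1cc(OC)c2c(c1)[C@H](CO[Si](C(C)C)(C(C)C)C(C)C)[C@@H](c1ccc(OCc3ccccc3)c(OC)c1)O2 | intermediate
21 | [(2S,3R)-2-Ar-7-methoxy-3-(TIPSOCH2)-2,3-dihydro-1-benzofuran-5-yl]methanol | OCc1cc(OC)c2c(c1)[C@H](CO[Si](C(C)C)(C(C)C)C(C)C)[C@@H](c1ccc(OCc3ccccc3)c(OC)c1)O2 | intermediate
22 | (2S,3R)-2-Ar-5-(bromomethyl)-7-methoxy-3-(TIPSOCH2)-2,3-dihydro-1-benzofuran | BrCc1cc(OC)c2c(c1)[C@H](CO[Si](C(C)C)(C(C)C)C(C)C)[C@@H](c1ccc(OCc3ccccc3)c(OC)c1)O2 | intermediate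
23 | 4-tert-butoxy-4-oxobutanoic acid | CC(C)(C)OC(=O)CCC(=O)O | starting material
24 | (R)-4-benzyl-1,3-oxazolidin-2-one | O=C1OC[C@@H](Cc2ccccc2)N1 | starting material
25 | mixed anhydride of 23 and pivalic acid (formed in the flask) | CC(C)(C)OC(=O)CCC(=O)OC(=O)C(C)(C)C | intermediate
26 | tert-butyl 4-[(4R)-4-benzyl-2-oxo-1,3-oxazolidin-3-yl]-4-oxobutanoate | CC(C)(C)OC(=O)CCC(=O)N1C(=O)OC[C@H]1Cc1ccccc1 | intermediate
27 | sodium (Z)-enolate of 26 (formed in the flask) | CC(C)(C)OC(=O)C/C=C(\[O-])N1C(=O)OC[C@H]1Cc1ccccc1.[Na+] | intermediate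
28 | tert-butyl (3R)-4-[(4R)-4-benzyl-2-oxo-1,3-oxazolidin-3-yl]-3-(DHB-methyl)-4-oxobutanoate | CC(C)(C)OC(=O)C[C@@H](Cc1cc(OC)c2c(c1)[C@H](CO[Si](C(C)C)(C(C)C)C(C)C)[C@@H](c1ccc(OCc3ccccc3)c(OC)c1)O2)C(=O)N1C(=O)OC[C@H]1Cc1ccccc1 | intermediate
29 | tert-butyl (3R)-3-(DHB-methyl)-4-hydroxybutanoate (formed in the flask) | CC(C)(C)OC(=O)C[C@@H](Cc1cc(OC)c2c(c1)[C@H](CO[Si](C(C)C)(C(C)C)C(C)C)[C@@H](c1ccc(OCc3ccccc3)c(OC)c1)O2)CO | intermediate
30 | (4R)-4-(DHB-methyl)oxolan-2-one | O=C1C[C@@H](Cc2cc(OC)c3c(c2)[C@H](CO[Si](C(C)C)(C(C)C)C(C)C)[C@@H](c2ccc(OCc4ccccc4)c(OC)c2)O3)CO1 | intermediate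
31 | methyl 4-hydroxy-3-methoxybenzoate | COC(=O)c1ccc(O)c(OC)c1 | starting material
32 | methyl 4-(2-tert-butoxy-2-oxoethoxy)-3-methoxybenzoate | COC(=O)c1ccc(OCC(=O)OC(C)(C)C)c(OC)c1 | intermediate
33 | 2-[2-methoxy-4-(methoxycarbonyl)phenoxy]acetic acid | COC(=O)c1ccc(OCC(=O)O)c(OC)c1 | intermediate
34 | mixed anhydride of 33 and pivalic acid (formed in the flask) | COC(=O)c1ccc(OCC(=O)OC(=O)C(C)(C)C)c(OC)c1 | intermediate
35 | methyl 4-{2-[(4R)-4-benzyl-2-oxo-1,3-oxazolidin-3-yl]-2-oxoethoxy}-3-methoxybenzoate | COC(=O)c1ccc(OCC(=O)N2C(=O)OC[C@H]2Cc2ccccc2)c(OC)c1 | intermediate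
36 | (Z)-dibutylboron enolate of 35 (formed in the flask) | COC(=O)c1ccc(O/C=C(\OB(CCCC)CCCC)N2C(=O)OC[C@H]2Cc2ccccc2)c(OC)c1 | intermediate
37 | (4R)-4-benzyl-3-{(2R,3S)-3-Ar-3-hydroxy-2-[2-methoxy-4-(methoxycarbonyl)phenoxy]propanoyl}-1,3-oxazolidin-2-one | COc1cc([C@H](O)[C@H](C(=O)N2C(=O)OC[C@H]2Cc2ccccc2)Oc2ccc(C(=O)OC)cc2OC)ccc1OCc1ccccc1 | intermediate
38 | methyl 4-{[(1S,2S)-1-Ar-1,3-dihydroxypropan-2-yl]oxy}-3-methoxybenzoate | COc1cc([C@H](O)[C@H](CO)Oc2ccc(C(=O)OC)cc2OC)ccc1OCc1ccccc1 | intermediate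
39 | methyl 4-{[(1S,2S)-1-Ar-1-hydroxy-3-(TBSO)propan-2-yl]oxy}-3-methoxybenzoate | COc1cc([C@H](O)[C@H](CO[Si](C)(C)C(C)(C)C)Oc2ccc(C(=O)OC)cc2OC)ccc1OCc1ccccc1 | intermediate
40 | (1R,2S)-1-Ar-3-(TBSO)-2-[2-methoxy-4-(methoxycarbonyl)phenoxy]propyl 4-nitrobenzoate | COc1cc([C@@H](OC(=O)c2ccc(cc2)[N+](=O)[O-])[C@H](CO[Si](C)(C)C(C)(C)C)Oc2ccc(C(=O)OC)cc2OC)ccc1OCc1ccccc1 | intermediate
41 | methyl 4-{[(1R,2S)-1-Ar-1-hydroxy-3-(TBSO)propan-2-yl]oxy}-3-methoxybenzoate | COc1cc([C@@H](O)[C@H](CO[Si](C)(C)C(C)(C)C)Oc2ccc(C(=O)OC)cc2OC)ccc1OCc1ccccc1 | intermediate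
42 | methyl 4-{[(1R,2S)-1-Ar-1,3-bis(TBSO)propan-2-yl]oxy}-3-methoxybenzoate | COc1cc([C@@H](O[Si](C)(C)C(C)(C)C)[C@H](CO[Si](C)(C)C(C)(C)C)Oc2ccc(C(=O)OC)cc2OC)ccc1OCc1ccccc1 | intermediate
43 | (4-{[(1R,2S)-1-Ar-1,3-bis(TBSO)propan-2-yl]oxy}-3-methoxyphenyl)methanol | COc1cc([C@@H](O[Si](C)(C)C(C)(C)C)[C@H](CO[Si](C)(C)C(C)(C)C)Oc2ccc(CO)cc2OC)ccc1OCc1ccccc1 | intermediate
44 | 1-(bromomethyl)-4-{[(1R,2S)-1-Ar-1,3-bis(TBSO)propan-2-yl]oxy}-3-methoxybenzene | COc1cc([C@@H](O[Si](C)(C)C(C)(C)C)[C@H](CO[Si](C)(C)C(C)(C)C)Oc2ccc(CBr)cc2OC)ccc1OCc1ccccc1 | intermediate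
45 | lithium enolate of 30 (formed in the flask) | [Li+].[O-]C1=C[C@@H](Cc2cc(OC)c3c(c2)[C@H](CO[Si](C(C)C)(C(C)C)C(C)C)[C@@H](c2ccc(OCc4ccccc4)c(OC)c2)O3)CO1 | intermediate
46 | (3R,4R)-3-(4-{[(1R,2S)-1-Ar-1,3-bis(TBSO)propan-2-yl]oxy}-3-methoxybenzyl)-4-(DHB-methyl)oxolan-2-one | COc1cc([C@@H](O[Si](C)(C)C(C)(C)C)[C@H](CO[Si](C)(C)C(C)(C)C)Oc2ccc(C[C@H]3C(=O)OC[C@@H]3Cc3cc(OC)c4c(c3)[C@H](CO[Si](C(C)C)(C(C)C)C(C)C)[C@@H](c3ccc(OCc5ccccc5)c(OC)c3)O4)cc2OC)ccc1OCc1ccccc1 | intermediate
47 | target with both phenols as benzyl ethers | COc1cc([C@@H](O)[C@H](CO)Oc2ccc(C[C@H]3C(=O)OC[C@@H]3Cc3cc(OC)c4c(c3)[C@H](CO)[C@@H](c3ccc(OCc5ccccc5)c(OC)c3)O4)cc2OC)ccc1OCc1ccccc1 | intermediate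
48 | (3R,4R)-3-[(4-{[(1R,2S)-1,3-dihydroxy-1-(4-hydroxy-3-methoxyphenyl)propan-2-yl]oxy}-3-methoxyphenyl)methyl]-4-{[(2S,3R)-2-(4-hydroxy-3-methoxyphenyl)-3-(hydroxymethyl)-7-methoxy-2,3-dihydro-1-benzofuran-5-yl]methyl}oxolan-2-one | COc1cc([C@@H](O)[C@H](CO)Oc2ccc(C[C@H]3C(=O)OC[C@@H]3Cc3cc(OC)c4c(c3)[C@H](CO)[C@@H](c3ccc(O)c(OC)c3)O4)cc2OC)ccc1O | target

Total step count: 30
Longest linear sequence: 18 steps (steps 1–13, 15, 16, 28–30)

**Steps most likely to fail**

**1. Step 10 (gold cascade).**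
- Risk: once gold is bound the ynol ether has ketene-oxonium character. Three processes may then run faster than attack by the furan: heterolysis of the C2–O1 bond (C2 is a secondary benzylic carbon para to an alkoxy group), a [3,3] shift onto ring D, or hydration by traces of water. The arene oxide may also open toward C6.
- Fallback: it sets out from methyl vanillate 31 and aldehyde 9 and comes back at alcohol 21. Ring C is taken from an existing arene instead of being made.
- Building the imide: bromination of 31 (Br2, AcOH) should give methyl 5-bromovanillate F1, and MOMCl with i-Pr2NEt the MOM ether F2. The coupling of step 3 gives the ethyl arylacetate F3. LiOH (one equivalent, 0 °C) cleaves only the aliphatic ester to the arylacetic acid F4. Acylation of 6 as in step 5 gives the imide F5.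
- Setting C3 and closing the ring: the boron aldol of step 6 with 9 gives the syn-aldol adduct F6. NaBH4 in THF–H2O removes the auxiliary and keeps the benzoate, giving the diol F7. HCl in MeOH–THF takes off the MOM group, and the p-alkoxybenzylic carbinol ionises and is captured by the freed phenol anti to the C3 substituent. This gives the trans-dihydrobenzofuran ester F8, in which C2 is set by the auxiliary-derived C3.
- Return: TIPSCl gives the TIPS ether F9, and i-Bu2AlH reduces its ester to 21.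

**2. Step 9 (ynol ether).**
- Risk: silicon may migrate from the primary oxygen to the potassium alkoxide before vinylation. n-BuLi may metalate a benzylic or furan C–H bond. The acid-sensitive ethynyl ether may decompose on isolation.
- Fallback: it sets out from alcohol 13 and comes back at ethynyl ether 17. The oxygen is acylated and never turned into an alkoxide.
- Sequence: formic acetic anhydride and pyridine should give the formate F10. Wittig-type dichloromethylenation of the formyl group (PPh3, CCl4, THF, 60 °C) gives the 2,2-dichlorovinyl ether F11. n-BuLi (−78 °C) eliminates HCl to the same chloroethynyl ether 15 and exchanges chlorine for lithium to 16. Methanol then gives 17.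

**3. Step 23 (Mitsunobu inversion).**
- Risk: the oxyphosphonium ion sits on an electron-rich benzylic carbon. Partial ionisation would erode the inversion, and elimination toward the aryl enol ether may compete.
- Fallback: it sets out from threo alcohol 39 and comes back at erythro alcohol 41. The centre is reset by oxidation and reduction instead of substitution.
- Sequence: Dess–Martin periodinane buffered with NaHCO3 should give the ketone F12 without touching the neighbouring aryloxy centre. Corey–Bakshi–Shibata reduction follows with (R)-Me-CBS and BH3·SMe2 at −20 °C. This catalyst enantiomer is chosen on the model in which the aryl group is the large substituent. It delivers hydride under reagent control to give the 1R carbinol 41, and the methyl benzoate is not reduced at this temperature.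

**Further compounds**
F1 | step 10 | methyl 3-bromo-4-hydroxy-5-methoxybenzoate | COC(=O)c1cc(Br)c(O)c(OC)c1
F2 | step 10 | methyl 3-bromo-5-methoxy-4-(methoxymethoxy)benzoate | COCOc1c(Br)cc(cc1OC)C(=O)OC
F3 | step 10 | methyl 3-(2-ethoxy-2-oxoethyl)-5-methoxy-4-(methoxymethoxy)benzoate | CCOC(=O)Cc1cc(cc(OC)c1OCOC)C(=O)OC
F4 | step 10 | 2-[3-methoxy-5-(methoxycarbonyl)-2-(methoxymethoxy)phenyl]acetic acid | OC(=O)Cc1cc(cc(OC)c1OCOC)C(=O)OC
F5 | step 10 | methyl 3-{2-[(4S)-4-benzyl-2-oxo-1,3-oxazolidin-3-yl]-2-oxoethyl}-5-methoxy-4-(methoxymethoxy)benzoate | O=C1OC[C@H](Cc2ccccc2)N1C(=O)Cc1cc(cc(OC)c1OCOC)C(=O)OC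
F6 | step 10 | methyl 3-{(2S,3S)-3-Ar-1-[(4S)-4-benzyl-2-oxo-1,3-oxazolidin-3-yl]-3-hydroxy-1-oxopropan-2-yl}-5-methoxy-4-(methoxymethoxy)benzoate | COC(=O)c1cc(OC)c(OCOC)c(c1)[C@H](C(=O)N1C(=O)OC[C@@H]1Cc1ccccc1)[C@@H](c1ccc(OCc2ccccc2)c(OC)c1)O
F7 | step 10 | methyl 3-[(1S,2R)-1-Ar-1,3-dihydroxypropan-2-yl]-5-methoxy-4-(methoxymethoxy)benzoate | COC(=O)c1cc(OC)c(OCOC)c(c1)[C@H](CO)[C@@H](c1ccc(OCc2ccccc2)c(OC)c1)O
F8 | step 10 | methyl (2S,3R)-2-Ar-3-(hydroxymethyl)-7-methoxy-2,3-dihydro-1-benzofuran-5-carboxylate | COC(=O)c1cc(OC)c2c(c1)[C@H](CO)[C@@H](c1ccc(OCc3ccccc3)c(OC)c1)O2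
F9 | step 10 | methyl (2S,3R)-2-Ar-7-methoxy-3-(TIPSOCH2)-2,3-dihydro-1-benzofuran-5-carboxylate | COC(=O)c1cc(OC)c2c(c1)[C@H](CO[Si](C(C)C)(C(C)C)C(C)C)[C@@H](c1ccc(OCc3ccccc3)c(OC)c1)O2
F10 | step 9 | (1S,2R)-1-Ar-2-[4-(TBSOCH2)furan-2-yl]-3-(TIPSO)propyl formate | CC(C)(C)[Si](C)(C)OCc1coc(c1)[C@H](CO[Si](C(C)C)(C(C)C)C(C)C)[C@@H](c1ccc(OCc2ccccc2)c(OC)c1)OC=O
F11 | step 9 | (1S,2R)-1-Ar-2-[4-(TBSOCH2)furan-2-yl]-3-(TIPSO)propyl 2,2-dichlorovinyl ether | CC(C)(C)[Si](C)(C)OCc1coc(c1)[C@H](CO[Si](C(C)C)(C(C)C)C(C)C)[C@@H](c1ccc(OCc2ccccc2)c(OC)c1)OC=C(Cl)Cl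
F12 | step 23 | methyl 4-{[(2S)-1-Ar-1-oxo-3-(TBSO)propan-2-yl]oxy}-3-methoxybenzoate | COc1cc(C(=O)[C@H](CO[Si](C)(C)C(C)(C)C)Oc2ccc(C(=O)OC)cc2OC)ccc1OCc1ccccc1
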